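The north run reads 0 % product at 1.00 min, 8 % at 4.00 min and 13 % at 8.00 min, and dividing that last reading by its time gives 0.0163 min⁻¹, the yield pace: the fraction of the charged substrate that becomes product per minute, averaged from the start. The two flasks asked about can be reached from that run, one setting at a time.

| setting | north | north-west | autumn | summer |
|---|---|---|---|---|
| substrate | 0.056 M | 0.056 M | 0.015 M | 0.056 M |
| reagent | 0.101 M | 0.101 M | 0.0300 M | 0.101 M |
| capture agent | 0.084 M | 0.056 M | 0.0560 M | 0.0560 M |
| free catalyst | 56 µM | 56 µM | 56 µM | 56 µM |
| second catalyst | 6.2 mM | 12 mM | 6.2 mM | 6.2 mM |
| temperature | 50 °C | 50 °C | 50 °C | 50 °C |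
| remark | run made earlier | run made earlier |  |  |
| time |  |  | 5.0 min | 20 min |

- north (time / min: product / %): 0.500: 0; 1.00: 0; 2.00: 4; 4.00: 8; 8.00: 13
- north-west (time / min: product / %): 0.500: 1; 1.00: 0; 2.00: 4; 4.00: 11; 8.00: 24

(readings scatter by 1.5 percentage points)

1. which of the two ends with the higher amount of product, in percent of the substrate charged ("neither" if they lie within 2 percentage points) (autumn / summer / neither)
2. product at the end, in percent of the substrate charged, autumn
3. product at the end, in percent of the substrate charged, summer

- the numbers in the tables scatter with a standard deviation of 1.5 percentage points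
- steps under discussion: open intermediate + capture agent -> trapped intermediate; second catalyst + open intermediate <-> catalyst intermediate; substrate + free catalyst <-> free catalyst + open intermediate; reagent + catalyst intermediate -> second catalyst + product

Substrate comes first. At a fixed c(free catalyst), its opening is pseudo-first-order in substrate, so by hand a percent of the charge does not move with the charge. The pace therefore passes from 0.056 M to the 0.015 M of autumn unchanged, although no reading tests this.

Reagent comes next. It meets the catalyst intermediate after the open intermediate has branched, and the earlier runs hold it at 0.101 M. Autumn charges 0.0300 M, still more than its substrate, at 2.00 equivalents, so substrate remains the limiting reagent and the reckoning leaves the pace alone.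

The north-west run then moves two settings together. It has twice the c(second catalyst) of the north run and less capture agent, 0.056 M against 0.084 M, and it reads 24 % at 8.00 min, more than the north run. Autumn and summer keep the second catalyst of the north run with the capture agent of the north-west run, and by hand less capture agent than in the north run raises the pace, while the loss of substrate over the longer time of summer lowers it. Neither correction is sized here, so the pace stands as read.

Time remains: 5.0 min for autumn, 20 min for summer. This reckoning gives autumn 8.15 % and summer 32.6 %.

The forecast, by another route, gives summer as the higher, with 7 % for autumn and 32 % for summer, on the ground that “the open intermediate then splits between the second catalyst (leading to product) and the capture agent (leading to loss)”.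

The flask gives summer as the higher, with 40.3 % against 8.82 % for autumn.

    open intermediate + capture agent → trapped intermediate (k = 2.04 L mol⁻¹ min⁻¹, Ea = 48.0 kJ mol⁻¹)
    second catalyst + open intermediate ⇌ catalyst intermediate (K = 3.00 L mol⁻¹, k = 37.7 L mol⁻¹ min⁻¹, Ea = 66.0 kJ mol⁻¹, ΔH = −20.0 kJ mol⁻¹)
    substrate + free catalyst ⇌ free catalyst + open intermediate (K = 0.795, k = 1170 L mol⁻¹ min⁻¹, Ea = 53.0 kJ mol⁻¹, ΔH = −42.0 kJ mol⁻¹)
    reagent + catalyst intermediate → second catalyst + product (k = 5110 L mol⁻¹ min⁻¹, Ea = 45.0 kJ mol⁻¹)
    (constants at 50 °C)

Summer stands 8.3 percentage points above the forecast, and at 20.0 min it still holds 34.9 % of its substrate. Its own mean pace is 0.0202 min⁻¹, faster than the pace read from the north run. The neighbour of autumn charged with 0.012 M of reagent, 0.800 equiv, is the further case: the pace over 5.00 min gives 8.15 %, and that flask holds 8.06 % product.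

Readings and results stem from a simulated flask on assumed constants, and the scatter is random.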